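**Retrosynthetic overview**

1. The p-coumarate is made last: acylation of the C6 alcohol with acryloyl chloride, then Heck arylation of the acrylate with 4-iodophenol.
2. The C4 methylidene comes from the C4 ketone of a trans-decalin β-hydroxy ketone in which C5, C6 and C7 are set together by base equilibration.
3. Key step: a regioselective one-carbon ring expansion (C3 inserted between C4 and C2) turns the cyclopentanone of a cis-hydrindanone ketol into the cyclohexanone of ring A.
4. Ring B is closed by intramolecular aldol (C5–C6) of a keto-aldehyde made by formyl delivery to a homoprenyl side chain (C6–C7).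
5. The C10 quaternary centre comes from Cu-catalysed asymmetric conjugate addition to 3-methylcyclopent-2-en-1-one. Ring order: bought five-membered ring, then ring B (aldol), then ring A (expanded to six).

Assumption: atom labels follow eudesmane numbering (C10 methyl-bearing quaternary carbon, C5 ring-fusion CH, C6 oxygen-bearing carbon, C7 isopropyl-bearing carbon, C4 methylidene carbon); β is the face of the C10 methyl group, α the opposite face.

**Route**

Step 1
Reactants: 1 3-methylcyclopent-2-en-1-one; 2 5-bromo-2-methylpent-2-ene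
Product: 4 (3S)-3-methyl-3-(4-methylpent-3-en-1-yl)cyclopentan-1-one, via Grignard reagent 3 (not isolated)
Conditions: 2, Mg, Et2O, reflux; then 1, Cu(OTf)2 (3 mol %), chiral C2-symmetric imidazolinium chloride (NHC precursor, 4 mol %), Et2O, −30 °C; aq. NH4Cl
Reagents that add atoms: none
Why: Cu-catalysed asymmetric conjugate addition of a Grignard reagent to a β-substituted cyclic enone, in which the chiral NHC–copper complex delivers the homoprenyl group to one enantiotopic face of the β-carbon and so sets the C10 quaternary centre (S in 4, ligand enantiomer chosen for this sense).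

Step 2
Reactants: 4 (3S)-3-methyl-3-(4-methylpent-3-en-1-yl)cyclopentan-1-one
Product: 6 (3aS,6R,7R,7aR)-7-hydroxy-3a-methyl-6-(propan-2-yl)octahydro-1H-inden-1-one (cis-fused; main diastereomer), via keto-aldehyde 5 (not isolated)
Conditions: Rh(acac)(CO)2 (1 mol %), tris(2,4-di-tert-butylphenyl) phosphite (5 mol %), CO/H2 (1:1, 40 bar), toluene, 80 °C; vent; then K2CO3, MeOH, 0 °C
Reagents that add atoms: carbon monoxide, [C-]#[O+]
Why: Proposed new method: Rh hydroformylation of the trisubstituted homoprenyl alkene with formyl delivery to its CH carbon (C7), run in one flask with base-mediated intramolecular aldol; the mono-phosphite Rh–H species is unsaturated enough to bind the hindered alkene, Rh adds to C7 because a tertiary alkyl–Rh at the CMe2 carbon cannot lead to an aldehyde (Keulemans' rule), and high CO pressure makes CO insertion faster than the β-hydride elimination that would walk the double bond to the chain end; aldehyde 5 then closes ring B through the C5 enolate onto C6 (six-ring aldol); the closest known reactions are bulky-phosphite Rh hydroformylation of cyclic trisubstituted terpene alkenes and tandem hydroformylation–aldol annulation of unsaturated ketones; the C5, C6 and C7 centres formed here are not final (ring-B epimers are carried on), because step 3 equilibrates them.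

Step 3
Reactants: 6 (3aS,6R,7R,7aR)-7-hydroxy-3a-methyl-6-(propan-2-yl)octahydro-1H-inden-1-one
Product: 10 (4aR,7S,8S,8aS)-8-hydroxy-4a-methyl-7-(propan-2-yl)octahydronaphthalen-1(2H)-one, via β-ketosilane 7 (not isolated), via cis-fused decalin ketol 8 (not isolated), via ring-opened keto-aldehyde 9 (not isolated)
Conditions: TMSCHN2 (2 equiv), Sc(OTf)3 (10 mol %), CH2Cl2, −40 → 0 °C; then NaOMe (0.5 equiv), MeOH, 0 °C → rt
Reagents that add atoms: (trimethylsilyl)diazomethane, C[Si](C)(C)C=[N+]=[N-]
Why: Lewis-acid-catalysed diazoalkane–ketone homologation (one-carbon ring expansion) in which the unbranched C2 methylene migrates in preference to the branched C5, after which methoxide cleaves the C–Si bond and equilibrates C5 (enolisation) and C6/C7 (retro-aldol/aldol through 9) to the all-equatorial, hydrogen-bonded trans-decalin ketol, which sets 5α-H, 6α-OH and 7β-isopropyl relative to C10.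

Step 4
Reactants: 10 (4aR,7S,8S,8aS)-8-hydroxy-4a-methyl-7-(propan-2-yl)octahydronaphthalen-1(2H)-one
Product: 11 (1S,2S,4aR,8aS)-4a-methyl-8-methylidene-2-(propan-2-yl)decahydronaphthalen-1-ol
Conditions: Zn, CH2Br2, TiCl4, THF/CH2Cl2, 0 °C → rt
Reagents that add atoms: dibromomethane, BrCBr
Why: Lombardo–Takai methylenation, whose non-basic zinc/titanium carbenoid converts the hindered, enolisable β-hydroxy ketone into the exocyclic methylidene without retro-aldol or epimerisation at C5.

Step 5
Reactants: 11 (1S,2S,4aR,8aS)-4a-methyl-8-methylidene-2-(propan-2-yl)decahydronaphthalen-1-ol; 12 acryloyl chloride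
Product: 13 (1S,2S,4aR,8aS)-4a-methyl-8-methylidene-2-(propan-2-yl)decahydronaphthalen-1-yl prop-2-enoate
Conditions: Et3N, DMAP (10 mol %), CH2Cl2, 0 °C → rt
Reagents that add atoms: none
Why: DMAP-catalysed O-acylation of the equatorial secondary alcohol with an acid chloride, which touches no stereocentre.

Step 6
Reactants: 13 (1S,2S,4aR,8aS)-4a-methyl-8-methylidene-2-(propan-2-yl)decahydronaphthalen-1-yl prop-2-enoate; 14 4-iodophenol
Product: 15 (1S,2S,4aR,8aS)-4a-methyl-8-methylidene-2-(propan-2-yl)decahydronaphthalen-1-yl (2E)-3-(4-hydroxyphenyl)prop-2-enoate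
Conditions: Pd(OAc)2 (5 mol %), Bu4NCl, NaHCO3, DMF, 60 °C
Reagents that add atoms: none
Why: Mizoroki–Heck coupling under Jeffery conditions, where syn-carbopalladation and syn-β-hydride elimination give the E-cinnamate, the electron-poor acrylate reacts far faster than the 1,1-disubstituted exocyclic alkene, and the free phenol is tolerated.

**Compound list**

1 | 3-methylcyclopent-2-en-1-one | CC1=CC(=O)CC1 | starting material
2 | 5-bromo-2-methylpent-2-ene | CC(C)=CCCBr | starting material
3 | (4-methylpent-3-en-1-yl)magnesium bromide | CC(C)=CCC[Mg]Br | intermediate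
4 | (3S)-3-methyl-3-(4-methylpent-3-en-1-yl)cyclopentan-1-one | O=C1C[C@@](C)(CCC=C(C)C)CC1 | intermediate
5 | 4-[(1S)-1-methyl-3-oxocyclopentyl]-2-(propan-2-yl)butanal (both C2 epimers) | O=C1C[C@@](C)(CCC(C=O)C(C)C)CC1 | intermediate
6 | (3aS,6R,7R,7aR)-7-hydroxy-3a-methyl-6-(propan-2-yl)octahydro-1H-inden-1-one (cis-fused; main diastereomer, ring-B epimers carried on) | O=C1CC[C@]2(C)CC[C@H](C(C)C)[C@@H](O)[C@H]12 | intermediate
7 | cis-fused 8-hydroxy-4a-methyl-7-(propan-2-yl)-2-(trimethylsilyl)octahydronaphthalen-1(2H)-one (ring-B configuration as in 6, both C2 epimers) | O=C1C([Si](C)(C)C)CC[C@]2(C)CC[C@H](C(C)C)[C@@H](O)[C@H]12 | intermediate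
8 | (4aR,7R,8R,8aR)-8-hydroxy-4a-methyl-7-(propan-2-yl)octahydronaphthalen-1(2H)-one (cis-fused) | O=C1CCC[C@]2(C)CC[C@H](C(C)C)[C@@H](O)[C@H]12 | intermediate
9 | 4-[(1R)-1-methyl-3-oxocyclohexyl]-2-(propan-2-yl)butanal (both C2 epimers) | O=CC(C(C)C)CC[C@@]1(C)CCCC(=O)C1 | intermediate
10 | (4aR,7S,8S,8aS)-8-hydroxy-4a-methyl-7-(propan-2-yl)octahydronaphthalen-1(2H)-one (trans-fused) | O=C1CCC[C@]2(C)CC[C@@H](C(C)C)[C@H](O)[C@@H]12 | intermediate
11 | (1S,2S,4aR,8aS)-4a-methyl-8-methylidene-2-(propan-2-yl)decahydronaphthalen-1-ol | C=C1CCC[C@]2(C)CC[C@@H](C(C)C)[C@H](O)[C@@H]12 | intermediate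
12 | acryloyl chloride | C=CC(=O)Cl | starting material
13 | (1S,2S,4aR,8aS)-4a-methyl-8-methylidene-2-(propan-2-yl)decahydronaphthalen-1-yl prop-2-enoate | C=C1CCC[C@]2(C)CC[C@@H](C(C)C)[C@H](OC(=O)C=C)[C@@H]12 | intermediate
14 | 4-iodophenol | Oc1ccc(I)cc1 | starting material
15 | (1S,2S,4aR,8aS)-4a-methyl-8-methylidene-2-(propan-2-yl)decahydronaphthalen-1-yl (2E)-3-(4-hydroxyphenyl)prop-2-enoate | C=C1CCC[C@]2(C)CC[C@@H](C(C)C)[C@H](OC(=O)/C=C/c3ccc(O)cc3)[C@@H]12 | target

**Step count and risks**

Total step count: 6. Longest linear sequence: 6 (steps 1 to 6).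

The three steps most likely to fail:

Step 1 (enantioselectivity of a Grignard conjugate addition that builds a quaternary centre on a five-membered enone). The fallback sets out from Grignard reagent 3 and comes back at 4. Compound 3 is added in 1,2-fashion to 3-methoxycyclopent-2-en-1-one F1, and acid work-up (Stork–Danheiser transposition) gives 3-(4-methylpent-3-en-1-yl)cyclopent-2-en-1-one F2. Cu-catalysed asymmetric conjugate addition of Me3Al to F2 (Cu(OTf)2, chiral ligand of the matching facial sense), a well-established way to add methyl to 3-alkyl cycloalkenones, then gives 4.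

Step 2 (the proposed new step; the alkene may not react, or the double bond may walk to the chain end and give the linear aldehyde). The fallback uses known chemistry, sets out from 4 and comes back at 5. A Me2AlCl-promoted ene reaction of 4 with paraformaldehyde puts a hydroxymethyl group on C7 and gives (3S)-3-[3-(hydroxymethyl)-4-methylpent-4-en-1-yl]-3-methylcyclopentan-1-one F3. Hydrogenation (H2, Pd/C) of the isopropenyl group gives (3S)-3-[3-(hydroxymethyl)-4-methylpentyl]-3-methylcyclopentan-1-one F4. Dess–Martin oxidation of F4 gives keto-aldehyde 5, which is cyclised to 6 with K2CO3/MeOH as in step 2.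

Step 3 (migration of the wrong carbon, O-alkylation of the free hydroxyl, or dehydration of the ketol during equilibration). The fallback is an Ito–Saegusa ring expansion that sets out from 6 and comes back at 8. LDA/TMSCl converts 6 into its bis-trimethylsilyl derivative (C6 silyl ether and kinetic C4=C2 silyl enol ether) F5. Et2Zn/CH2I2 cyclopropanation gives the siloxycyclopropane F6, and FeCl3 in DMF opens it to the ring-enlarged β-chloro ketone F7. K2CO3/MeOH eliminates HCl and frees the hydroxyl to give the cis-fused cyclohexenone ketol F8. H2, Pd/C reduces the enone to 8, and NaOMe/MeOH as in step 3 converts 8 into 10. The position of the new carbon is fixed here by the kinetic enol ether and does not depend on migratory preference.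

**Further compounds**

F1 | step 1 | 3-methoxycyclopent-2-en-1-one | COC1=CC(=O)CC1
F2 | step 1 | 3-(4-methylpent-3-en-1-yl)cyclopent-2-en-1-one | CC(C)=CCCC1=CC(=O)CC1
F3 | step 2 | (3S)-3-[3-(hydroxymethyl)-4-methylpent-4-en-1-yl]-3-methylcyclopentan-1-one | O=C1C[C@@](C)(CCC(CO)C(C)=C)CC1
F4 | step 2 | (3S)-3-[3-(hydroxymethyl)-4-methylpentyl]-3-methylcyclopentan-1-one | O=C1C[C@@](C)(CCC(CO)C(C)C)CC1
F5 | step 3 | bis-trimethylsilyl derivative of 6 (C6 trimethylsilyl ether, C4=C2 trimethylsilyl enol ether) | C[Si](C)(C)OC1=CC[C@]2(C)CC[C@H](C(C)C)[C@@H](O[Si](C)(C)C)[C@H]12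
F6 | step 3 | siloxycyclopropane from F5 (methylene bridging C4 and C2) | C[Si](C)(C)OC13CC3C[C@]2(C)CC[C@H](C(C)C)[C@@H](O[Si](C)(C)C)[C@H]12
F7 | step 3 | cis-fused 3-chloro-4a-methyl-7-(propan-2-yl)-8-[(trimethylsilyl)oxy]octahydronaphthalen-1(2H)-one | O=C1CC(Cl)C[C@]2(C)CC[C@H](C(C)C)[C@@H](O[Si](C)(C)C)[C@H]12
F8 | step 3 | cis-fused 8-hydroxy-4a-methyl-7-(propan-2-yl)-4a,5,6,7,8,8a-hexahydronaphthalen-1(4H)-one | O=C1C=CC[C@]2(C)CC[C@H](C(C)C)[C@@H](O)[C@H]12
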